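**Strategy.** Ring A is disconnected to a 2,2-dimethylfuran-3(2H)-one: the segment O–C2(Me2)–C3(=O)–C4 of the oxepane is this heterocycle, and its enone bond C4=C7 can add across the isopropenyl alkene C5=C6. One irradiation of furanone 20, which already carries rings C and D, both tertiary acetates and the C11 isopropenyl group, forms C6–C7 and C4–C5, closes ring B and stores ring A as a cis-fused cyclobutane with three new stereocentres; push–pull cleavage of C4–C7 then unveils the oxepanone. Furanone 20 is built linearly from farnesyl acetate by an epoxide cascade (rings C, D), a Sharpless epoxidation–cuprate opening (C10, C11) and a late furanone closure.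

Key step: step 16

Remark: the target is taken with the configuration written (chain numbering 3S,6S,7S,10R,11S,14S,15S,18S,19S,22S); this numbering (C2–C23) is used for all intermediates, and "ring C/D unit" means the (3S,5aS,6S,7S,9aS)-3-(tert-butyldimethylsilyloxy)-2,2,5a,7-tetramethyldecahydro-1-benzoxepin-6-yl group (C14–C23, its position 7 being C15).

Step 1
Reactants: 1 (2E,6E)-farnesyl acetate
Product: 2 (2E,6S,7S,10S)-6,7:10,11-diepoxy-3,7,11-trimethyldodec-2-en-1-yl acetate
Conditions: KHSO5 (Oxone), ent-Shi ketone (1,2:4,5-di-O-isopropylidene-β-L-erythro-2,3-hexodiulo-2,6-pyranose, 0.5 equiv), K2CO3, Bu4NHSO4, Na2B4O7 buffer pH 10.5, MeCN/CH2(OMe)2, 0 °C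
Reagents that add atoms: potassium peroxymonosulfate [K+].OOS(=O)(=O)[O-]
Why: Shi asymmetric epoxidation, in which the chiral dioxirane attacks the two electron-rich trisubstituted alkenes through the spiro transition state (the L-series ketone giving the S-configured CH carbons) while the 2,3-alkene is deactivated by the allylic acetate.

Step 2
Reactants: 2 diepoxy acetate
Product: 3 (2E,6S,7S,10S)-6,7:10,11-diepoxy-3,7,11-trimethyldodec-2-en-1-ol
Conditions: K2CO3, MeOH, 20 °C
Reagents that add atoms: none
Why: Base-catalysed transesterification (methanolysis) frees the allylic alcohol and leaves both epoxides untouched.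

Step 3
Reactants: 3 diepoxy alcohol
Product: 5 (2E,6S,7S,10S)-1-bromo-6,7:10,11-diepoxy-3,7,11-trimethyldodec-2-ene, via allylic mesylate 4 (not isolated)
Conditions: MsCl, Et3N, THF, −40 °C; then LiBr, THF, 0 °C
Reagents that add atoms: methanesulfonyl chloride CS(=O)(=O)Cl (atoms kept in 4 only); lithium bromide [Li+].[Br-]
Why: Mesylation followed by SN2 displacement with bromide at the primary allylic carbon gives the bromide under neutral, cold conditions that spare the epoxides.

Step 4
Reactants: 5 allylic bromide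
Product: 6 tert-butyl (4E,8S,9S,12S)-8,9:12,13-diepoxy-5,9,13-trimethyltetradec-4-enoate
Conditions: tert-butyl acetate, LiN(iPr)2, THF, −78 °C; then 5, DMPU, −78 → −20 °C
Reagents that add atoms: tert-butyl acetate CC(=O)OC(C)(C)C
Why: SN2 alkylation of the ester enolate at the primary allylic bromide adds C12 and C11 and installs the carboxyl group that is to end the cascade.

Step 5
Reactants: 6 diepoxy ester
Product: 7 tricyclic δ-lactone (ring C/D unit whose side chain C13–C12–C11(=O) is closed as a trans-fused six-membered lactone on the C15 oxygen; 14S,15S,18S,19S,22S; C22 OTBS)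
Conditions: TBSOTf, 2,6-di-tert-butyl-4-methylpyridine, CH2Cl2, −78 °C
Reagents that add atoms: tert-butyldimethylsilyl trifluoromethanesulfonate CC(C)(C)[Si](C)(C)OS(=O)(=O)C(F)(F)F
Why: Silyl-triflate-promoted tandem oxa-/carbacyclisation of a 1,5-diepoxide with lactone termination: the silylated terminal epoxide is opened at C23 by the C18–C19 epoxide oxygen, the epoxonium ion is opened at C19 with inversion by C14 of the E-alkene through a chair (C18 and C22 retained, H14 axial), and the C15 cation is captured anti by the ester carbonyl with loss of 2-methylpropene (ambreinolide-type lactonisation), which leaves O15 equatorial and the initiating silyl group as the C22 protecting group.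

Step 6
Reactants: 7 δ-lactone
Product: 8 lactol of 7 (C11 hemiacetal, both anomers)
Conditions: i-Bu2AlH, CH2Cl2, −78 °C
Reagents that add atoms: none
Why: Partial hydride reduction of a lactone at low temperature stops at the six-membered lactol.

Step 7
Reactants: 8 lactol
Product: 9 ethyl (2Z)-2-methyl-5-(7-hydroxy ring C/D unit)pent-2-enoate
Conditions: ethyl 2-[bis(2,2,2-trifluoroethoxy)phosphoryl]propanoate, KN(SiMe3)2, 18-crown-6, THF, −78 °C; then 8, −78 → −20 °C
Reagents that add atoms: ethyl 2-[bis(2,2,2-trifluoroethoxy)phosphoryl]propanoate CCOC(=O)C(C)P(=O)(OCC(F)(F)F)OCC(F)(F)F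
Why: Still–Gennari olefination of the ring-opened hydroxy aldehyde gives the Z-trisubstituted enoate (C10=C11) under kinetic control of the electron-poor phosphonate.

Step 8
Reactants: 9 Z-enoate
Product: 10 (2Z)-2-methyl-5-(7-hydroxy ring C/D unit)pent-2-en-1-ol
Conditions: i-Bu2AlH, CH2Cl2, −78 → 0 °C
Reagents that add atoms: none
Why: 1,2-Reduction of the enoate with i-Bu2AlH gives the allylic alcohol with the Z geometry unchanged.

Step 9
Reactants: 10 Z-allylic alcohol
Product: 11 (10R,11S)-epoxy alcohol, [(2R,3S)-2-methyl-3-[2-(7-hydroxy ring C/D unit)ethyl]oxiran-2-yl]methanol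
Conditions: Ti(OiPr)4, D-(−)-diisopropyl tartrate, t-BuOOH, 4 Å MS, CH2Cl2, −20 °C
Reagents that add atoms: tert-butyl hydroperoxide CC(C)(C)OO
Why: Sharpless asymmetric epoxidation, in which the D-(−)-tartrate complex delivers oxygen to the alkene face that makes C10 R (reagent control, remote ring stereocentres not involved) and the Z geometry fixes C11 relative to C10.

Step 10
Reactants: 11 epoxy alcohol
Product: 12 (10S,11S)-triol, (2S,3S)-2-methyl-3-(prop-1-en-2-yl)-5-(7-hydroxy ring C/D unit)pentane-1,2-diol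
Conditions: CH2=C(CH3)MgBr (excess), CuI (20 mol %), THF, −30 → 0 °C
Reagents that add atoms: isopropenylmagnesium bromide CC(=C)[Mg]Br
Why: Copper-catalysed Grignard opening of a 2-methyl-2,3-epoxy alcohol is an SN2 attack at the less substituted carbon C11 with inversion, which places the isopropenyl group on C11 and leaves C10 as the tertiary alcohol with its configuration intact.

Step 11
Reactants: 12 triol
Product: 14 terminal C9–C10 epoxide, (2S)-2-methyl-2-[(3S)-4-methyl-1-(7-hydroxy ring C/D unit)pent-4-en-3-yl]oxirane, via primary tosylate 13 (not isolated)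
Conditions: NaH, N-tosylimidazole, THF, 0 → 20 °C
Reagents that add atoms: N-tosylimidazole Cc1ccc(cc1)S(=O)(=O)n1ccnc1 (atoms kept in 13 only)
Why: Selective sulfonylation of the primary alkoxide and intramolecular Williamson closure by the neighbouring tertiary alkoxide give the epoxide without touching the C10 stereocentre.

Step 12
Reactants: 14 terminal epoxide
Product: 16 (10R,11S)-alkynyl diol (5R,6S)-5-methyl-6-(prop-1-en-2-yl)-8-(7-hydroxy ring C/D unit)oct-1-yn-5-ol, via silylalkyne 15 (not isolated)
Conditions: Me3SiC≡CCH3, n-BuLi, THF, −78 °C; 14, DMPU, −78 → 20 °C; then K2CO3, MeOH, 20 °C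
Reagents that add atoms: 1-(trimethylsilyl)prop-1-yne CC#C[Si](C)(C)C
Why: Propargylation by SN2 opening of the 2,2-disubstituted epoxide at its CH2 terminus adds C8, C7 and C4 and regenerates the C10 tertiary alcohol, and carbonate methanolysis removes the alkynyl silyl group.

Step 13
Reactants: 16 alkynyl diol
Product: 17 diacetate of 16 (C10 OAc and C15 OAc)
Conditions: Ac2O, DMAP, Et3N, CH2Cl2, 40 °C
Reagents that add atoms: acetic anhydride CC(=O)OC(C)=O
Why: DMAP-catalysed (Steglich) acetylation of both tertiary alcohols, placed here so that a free C10 hydroxyl never coexists with the ynone or the furanone, to whose C7 it could add in a five-membered mode.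

Step 14
Reactants: 17 alkyne diacetate
Product: 18 ynone (17 acylated at C4: AcO–C2Me2–C3(=O)–C4≡C7)
Conditions: 2-acetoxy-2-methylpropanoyl chloride, PdCl2(PPh3)2 (2 mol %), CuI (4 mol %), Et3N, THF, 20 °C
Reagents that add atoms: 2-acetoxy-2-methylpropanoyl chloride CC(=O)OC(C)(C)C(Cl)=O
Why: Acyl Sonogashira coupling (copper acetylide transferred to the acylpalladium species) forms the C3–C4 bond under weakly basic conditions that the tertiary acetates tolerate.

Step 15
Reactants: 18 ynone
Product: 20 furanone, 5-substituted 2,2-dimethylfuran-3(2H)-one carrying C8–C9–C10(Me)(OAc)–C11(isopropenyl)–C12–C13–(7-acetoxy ring C/D unit), via hydroxy ynone 19 (not isolated)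
Conditions: K2CO3, MeOH, 0 °C; then 1 M HCl, THF, 20 °C
Reagents that add atoms: none
Why: Methanolysis cleaves only the ketone-activated acetate and the freed tertiary hydroxyl adds to C7 of the ynone (5-endo-dig oxa-Michael cyclisation, any β-methoxy enone being converged by the acid) to give the 3(2H)-furanone.

Step 16
Reactants: 20 furanone
Product: 21 cis-fused cyclobutane photoadduct (C6–C7 and C4–C5 formed; 4R,6S,7R)
Conditions: hν (350 nm, Pyrex), degassed MeCN (2 mM), 20 °C
Reagents that add atoms: none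
Why: Excitation and intersystem crossing give the furanone triplet, whose β-carbon C7 bonds to C6 of the isopropenyl group to close ring B through a chair-like six-membered transition state (6-exo-trig, 1,6-closure), after which the 1,4-diradical at C4 and C5 collapses to the cyclobutane. The closest known reaction type is the intramolecular enone–alkene [2+2] photocycloaddition of 3(2H)-furanones and related 4-oxa-enones, which give fused adducts with four-atom tethers. C6 is set against C11 in the first bond formation, with the C12 chain and the C10 methyl group equatorial and the small C10 acetoxy group axial, so that C5 lies on the tether face syn to H11. C7 and C4 then follow from geometry, because the cyclobutane can only be cis-fused to ring B and to the five-membered ring. The step needs the fused and not the crossed adduct, which the preference for six- over seven-membered first closure secures, and the correct alkene face, which rests on the chair preference and is the main uncertainty. High dilution in degassed solvent suppresses furanone dimerisation and quenching.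

Step 17
Reactants: 21 photoadduct
Product: 22 oxepan-3-one (rings A and B complete, C7–H trans to the C6 methyl group; 6S,7S)
Conditions: BF3·OEt2, Et3SiH, CH2Cl2, −78 → −40 °C; aq. NaHCO3
Reagents that add atoms: none
Why: Proposed new method: coordination of BF3 to the C3 ketone lets the ring-oxygen lone pair push open the strained C4–C7 bond of the donor–acceptor cyclobutane (closest known types: Lewis-acid opening of 2-alkoxycyclobutyl ketones and the retro-aldol half of the de Mayo reaction) to a boron enolate and a seven-membered oxocarbenium ion, which Et3SiH reduces at C7 by axial attack anti to the C6 methyl group as in reductive etherification, the enolate being protonated on work-up.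

Step 18
Reactants: 22 oxepanone
Product: 23 (3S)-alcohol
Conditions: (R)-2-methyl-CBS-oxazaborolidine [(3aR)-1-methyl-3,3-diphenyltetrahydro-1H,3H-pyrrolo[1,2-c][1,3,2]oxazaborole] (0.5 equiv), BH3·SMe2, THF, −20 °C
Reagents that add atoms: none
Why: Corey–Bakshi–Shibata reduction, in which the ketone binds with its large quaternary C2 side away from the catalyst so that the R catalyst delivers hydride to give the 3S alcohol under reagent control.

Step 19
Reactants: 23 alcohol
Product: 24 C3 acetate (three acetates, C22 OTBS)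
Conditions: Ac2O, DMAP, pyridine, 20 °C
Reagents that add atoms: acetic anhydride CC(=O)OC(C)=O
Why: DMAP-catalysed acetylation of the only free hydroxyl group.

Step 20
Reactants: 24 silyl ether
Product: 25 CNP0169816.1 (target)
Conditions: HF·pyridine, THF, 0 → 20 °C
Reagents that add atoms: none
Why: Fluoride-driven cleavage of the silyl ether under buffered acidic conditions leaves the secondary and both tertiary acetates in place.

**Compound list**

1 | (2E,6E)-farnesyl acetate | CC(=O)OC/C=C(\C)CC/C=C(\C)CCC=C(C)C | starting material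
2 | (2E,6S,7S,10S)-6,7:10,11-diepoxy-3,7,11-trimethyldodec-2-en-1-yl acetate | CC(=O)OC/C=C(\C)CC[C@@H]1O[C@@]1(C)CC[C@@H]1OC1(C)C | intermediate
3 | (2E,6S,7S,10S)-6,7:10,11-diepoxy-3,7,11-trimethyldodec-2-en-1-ol | OC/C=C(\C)CC[C@@H]1O[C@@]1(C)CC[C@@H]1OC1(C)C | intermediate
4 | allylic mesylate of 3 | CS(=O)(=O)OC/C=C(\C)CC[C@@H]1O[C@@]1(C)CC[C@@H]1OC1(C)C | intermediate
5 | (2E,6S,7S,10S)-1-bromo-6,7:10,11-diepoxy-3,7,11-trimethyldodec-2-ene | BrC/C=C(\C)CC[C@@H]1O[C@@]1(C)CC[C@@H]1OC1(C)C | intermediate
6 | tert-butyl (4E,8S,9S,12S)-8,9:12,13-diepoxy-5,9,13-trimethyltetradec-4-enoate | CC(C)(C)OC(=O)CC/C=C(\C)CC[C@@H]1O[C@@]1(C)CC[C@@H]1OC1(C)C | intermediate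
7 | tricyclic δ-lactone (C11 carbonyl on O15, C22 OTBS; 14S,15S,18S,19S,22S) | O=C1CC[C@H]2[C@]3(C)CC[C@H](O[Si](C)(C)C(C)(C)C)C(C)(C)O[C@H]3CC[C@]2(C)O1 | intermediate
8 | lactol of 7 (C11 hemiacetal, both anomers) | OC1CC[C@H]2[C@]3(C)CC[C@H](O[Si](C)(C)C(C)(C)C)C(C)(C)O[C@H]3CC[C@]2(C)O1 | intermediate
9 | ethyl (2Z)-2-methyl-5-(7-hydroxy ring C/D unit)pent-2-enoate | CCOC(=O)/C(C)=C\CC[C@H]1[C@]2(C)CC[C@H](O[Si](C)(C)C(C)(C)C)C(C)(C)O[C@H]2CC[C@]1(C)O | intermediate
10 | (2Z)-2-methyl-5-(7-hydroxy ring C/D unit)pent-2-en-1-ol | OC/C(C)=C\CC[C@H]1[C@]2(C)CC[C@H](O[Si](C)(C)C(C)(C)C)C(C)(C)O[C@H]2CC[C@]1(C)O | intermediate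
11 | (10R,11S)-epoxy alcohol | OC[C@@]1(C)O[C@H]1CC[C@H]1[C@]2(C)CC[C@H](O[Si](C)(C)C(C)(C)C)C(C)(C)O[C@H]2CC[C@]1(C)O | intermediate
12 | (10S,11S)-triol with C11 isopropenyl | OC[C@@](C)(O)[C@H](C(C)=C)CC[C@H]1[C@]2(C)CC[C@H](O[Si](C)(C)C(C)(C)C)C(C)(C)O[C@H]2CC[C@]1(C)O | intermediate
13 | primary (C9) tosylate of 12 | Cc1ccc(cc1)S(=O)(=O)OC[C@@](C)(O)[C@H](C(C)=C)CC[C@H]1[C@]2(C)CC[C@H](O[Si](C)(C)C(C)(C)C)C(C)(C)O[C@H]2CC[C@]1(C)O | intermediate
14 | terminal C9–C10 epoxide (10S,11S) | C1O[C@@]1(C)[C@H](C(C)=C)CC[C@H]1[C@]2(C)CC[C@H](O[Si](C)(C)C(C)(C)C)C(C)(C)O[C@H]2CC[C@]1(C)O | intermediate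
15 | C4-trimethylsilyl alkyne of 16 | C[Si](C)(C)C#CCC[C@@](C)(O)[C@H](C(C)=C)CC[C@H]1[C@]2(C)CC[C@H](O[Si](C)(C)C(C)(C)C)C(C)(C)O[C@H]2CC[C@]1(C)O | intermediate
16 | (10R,11S)-alkynyl diol | C#CCC[C@@](C)(O)[C@H](C(C)=C)CC[C@H]1[C@]2(C)CC[C@H](O[Si](C)(C)C(C)(C)C)C(C)(C)O[C@H]2CC[C@]1(C)O | intermediate
17 | alkyne diacetate (C10 OAc, C15 OAc) | C#CCC[C@@](C)(OC(C)=O)[C@H](C(C)=C)CC[C@H]1[C@]2(C)CC[C@H](O[Si](C)(C)C(C)(C)C)C(C)(C)O[C@H]2CC[C@]1(C)OC(C)=O | intermediate
18 | ynone with C2 acetate | CC(=O)OC(C)(C)C(=O)C#CCC[C@@](C)(OC(C)=O)[C@H](C(C)=C)CC[C@H]1[C@]2(C)CC[C@H](O[Si](C)(C)C(C)(C)C)C(C)(C)O[C@H]2CC[C@]1(C)OC(C)=O | intermediate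
19 | hydroxy ynone (C2 OH) | CC(C)(O)C(=O)C#CCC[C@@](C)(OC(C)=O)[C@H](C(C)=C)CC[C@H]1[C@]2(C)CC[C@H](O[Si](C)(C)C(C)(C)C)C(C)(C)O[C@H]2CC[C@]1(C)OC(C)=O | intermediate
20 | furanone with tethered isopropenyl group (key-step precursor) | O=C1C=C(CC[C@@](C)(OC(C)=O)[C@H](C(C)=C)CC[C@H]2[C@]3(C)CC[C@H](O[Si](C)(C)C(C)(C)C)C(C)(C)O[C@H]3CC[C@]2(C)OC(C)=O)OC1(C)C | intermediate
21 | cis-fused cyclobutane photoadduct | O=C1[C@@H]3C[C@]2(C)[C@]3(CC[C@@](C)(OC(C)=O)[C@H]2CC[C@H]2[C@]3(C)CC[C@H](O[Si](C)(C)C(C)(C)C)C(C)(C)O[C@H]3CC[C@]2(C)OC(C)=O)OC1(C)C | intermediate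
22 | oxepan-3-one (rings A–D complete) | O=C1CC[C@]2(C)[C@H](CC[C@@](C)(OC(C)=O)[C@H]2CC[C@H]2[C@]3(C)CC[C@H](O[Si](C)(C)C(C)(C)C)C(C)(C)O[C@H]3CC[C@]2(C)OC(C)=O)OC1(C)C | intermediate
23 | (3S)-alcohol | O[C@H]1CC[C@]2(C)[C@H](CC[C@@](C)(OC(C)=O)[C@H]2CC[C@H]2[C@]3(C)CC[C@H](O[Si](C)(C)C(C)(C)C)C(C)(C)O[C@H]3CC[C@]2(C)OC(C)=O)OC1(C)C | intermediate
24 | triacetate, C22 TBS ether | CC(=O)O[C@H]1CC[C@]2(C)[C@H](CC[C@@](C)(OC(C)=O)[C@H]2CC[C@H]2[C@]3(C)CC[C@H](O[Si](C)(C)C(C)(C)C)C(C)(C)O[C@H]3CC[C@]2(C)OC(C)=O)OC1(C)C | intermediate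
25 | CNP0169816.1 | CC(=O)O[C@H]1CC[C@]2(C)[C@H](CC[C@@](C)(OC(C)=O)[C@H]2CC[C@H]2[C@]3(C)CC[C@H](O)C(C)(C)O[C@H]3CC[C@]2(C)OC(C)=O)OC1(C)C | target

**Total step count:** 20. **Longest linear sequence:** 20 steps (1 → 25).

**Steps most likely to fail**

Step 17 (carries the label). The oxocarbenium ion may lose H8 faster than it takes hydride, hydride may arrive syn to the C6 methyl group, or BF3 may ionise a tertiary acetate. The fallback sets out from 21 and returns at 22 by two known reaction types, replacing ionic hydride delivery by surface hydrogenation. Warming 21 with pyridinium p-toluenesulfonate in toluene (acid-catalysed opening of an alkoxycyclobutyl ketone, ended by proton loss) should give the ring A enol ether F1, the oxepan-3-one with a C7=C8 double bond. Hydrogenation of F1 (H2, Pd/C, EtOAc) should add hydrogen anti to the axial C6 methyl and C10 acetoxy groups and give 22.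

Step 16 (key step). The alkene may present the wrong face (C6 epimer of ring B) or close in the crossed sense. The fallback sets out from 18 and returns at 22, using a classical de Mayo reaction of an open-chain β-diketone instead of the furanone chromophore. Hydration of ynone 18 (NaAuCl4, aqueous MeOH) should give β-diketone F2, whose C2 acetate prevents furanone formation. Irradiation of its hydrogen-bonded enol joins C7 to C6 and C4 to C5, and the cyclobutanol retro-aldolises at once to the ring B 1,5-diketone F3. K2CO3 in MeOH removes the activated C2 acetate to give hydroxy diketone F4. Reductive etherification (Et3SiH, TMSOTf, CH2Cl2, −78 °C) of the tertiary hydroxyl with the C7 ketone then closes ring A to 22.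

Step 5. The cascade may stop by proton loss from the C15 cation instead of capture by the ester, or start at the internal epoxide. The fallback sets out from 6 and returns at 7, taking the C15–O bond formation out of the cascade. The silyl-triflate cascade is allowed to end by elimination, as known for trisubstituted alkene terminators, giving the bicyclic ester with a C15 exocyclic methylene group F5 (ring isomers behave alike). Trifluoroacetic acid (CH2Cl2, 0 °C) then protonates the alkene, and the ester carbonyl closes the δ-lactone on the equatorial side of C15 (acid-mediated Markovnikov lactonisation, as for ambreinolide), giving 7.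

**Further compounds**

F1 | step 17 | ring A enol ether (C7=C8) of oxepan-3-one 22 | O=C1CC[C@]2(C)C(=CC[C@@](C)(OC(C)=O)[C@H]2CC[C@H]2[C@]3(C)CC[C@H](O[Si](C)(C)C(C)(C)C)C(C)(C)O[C@H]3CC[C@]2(C)OC(C)=O)OC1(C)C
F2 | step 16 | β-diketone (C3, C7 diketone, C2 OAc) from hydration of 18 | CC(=O)OC(C)(C)C(=O)CC(=O)CC[C@@](C)(OC(C)=O)[C@H](C(C)=C)CC[C@H]1[C@]2(C)CC[C@H](O[Si](C)(C)C(C)(C)C)C(C)(C)O[C@H]2CC[C@]1(C)OC(C)=O
F3 | step 16 | ring B 1,5-diketone with C2 acetate | CC(=O)OC(C)(C)C(=O)CC[C@]1(C)C(=O)CC[C@@](C)(OC(C)=O)[C@H]1CC[C@H]1[C@]2(C)CC[C@H](O[Si](C)(C)C(C)(C)C)C(C)(C)O[C@H]2CC[C@]1(C)OC(C)=O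
F4 | step 16 | ring B hydroxy 1,5-diketone (C2 OH) | CC(C)(O)C(=O)CC[C@]1(C)C(=O)CC[C@@](C)(OC(C)=O)[C@H]1CC[C@H]1[C@]2(C)CC[C@H](O[Si](C)(C)C(C)(C)C)C(C)(C)O[C@H]2CC[C@]1(C)OC(C)=O
F5 | step 5 | bicyclic tert-butyl ester with C15 exocyclic methylene | CC(C)(C)OC(=O)CC[C@H]1[C@]2(C)CC[C@H](O[Si](C)(C)C(C)(C)C)C(C)(C)O[C@H]2CCC1=C
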